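**Plan**

Retrosynthesis: the fumaramide N–C(O) bond and the C1–sorbyl bond are cut first; then, in one operation, the ring bond C1–C6 and the C8–CH3 bond; then the C6=C8 bond of a butenolide and the C3–acetyl bond, which leads back to an open-chain tertiary carbinol (C5) made from (R)-lactic acid.
Locants and enabling feature: ring A is the carbocycle C1–C6 (C5 the O-bearing quaternary carbon, C6 the fusion CH), ring B the lactone C5–O–C7(=O)–C8–C6. C1 is bonded to C6, the β-carbon of the lactone carbonyl C7, and is joined to it through the chain C2–C5 that hangs on ring B at C5; the C8 methyl lies on the convex face of the cis-fused bicycle, cis to H-6.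
Forward order: C5 stereocentre → propenyl ethyl ketone carbinol → phthalimidoacetate → ring B (ozonolysis, aldol condensation) → β-diketone side chain → ring A together with the C8 methyl → imide exchanged for Boc → sorbyl group on C1 → fumaroyl group on N.
The imide is removed before C1 is acylated, because hydrazine would condense with a 2-acyl-1,3-dione.
Stereochemistry: C5 from (R)-lactic acid through its cis pivalaldehyde acetal (allylation with retention); C6 from the cis ring fusion forced by the tether at C5; C8 from methylation of the bicyclic lactone enolate on its convex face.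

Key step: step 10

Remark: the 1,3-dione and 2-acyl-1,3-dione units are tautomeric and are each written as one enol form; diketone 17 is written in its keto form with C3 unspecified.

**Route**

Step 1
Reactants: 1 (R)-lactic acid; 2 pivalaldehyde
Product: 3 (2R,5R)-2-tert-butyl-5-methyl-1,3-dioxolan-4-one (cis acetal)
Conditions: TsOH·H2O (cat.), H2SO4 (cat.), pentane, reflux, Dean–Stark; crystallisation from pentane/Et2O at −78 °C
Reagents that add atoms: pivalaldehyde 2, CC(C)(C)C=O
Why: acid-catalysed acetalisation with azeotropic water removal (the template step of self-regeneration of stereocentres) should favour the cis acetal, whose new centre C2 is set under thermodynamic control by the lactate centre and secured by crystallisation.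

Step 2
Reactants: 3 (2R,5R)-2-tert-butyl-5-methyl-1,3-dioxolan-4-one; 4 allyl bromide
Product: 6 (2R,5S)-5-allyl-2-tert-butyl-5-methyl-1,3-dioxolan-4-one, via lithium enolate 5 (not isolated)
Conditions: LiN(iPr)2 (1.1 equiv), THF, −78 °C; allyl bromide, −78 → −30 °C
Reagents that add atoms: allyl bromide 4, C=CCBr
Why: enolate alkylation in which the electrophile should enter anti to the tert-butyl group on C2, so that allyl takes the place of the former hydrogen and C5 is rebuilt with retention.

Step 3
Reactants: 6 (2R,5S)-5-allyl-2-tert-butyl-5-methyl-1,3-dioxolan-4-one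
Product: 7 (2R,5S)-2-tert-butyl-5-methyl-5-[(E)-prop-1-enyl]-1,3-dioxolan-4-one (any Z isomer serves equally)
Conditions: RuHCl(CO)(PPh3)3 (3 mol %), toluene, 100 °C
Reagents that add atoms: none
Why: ruthenium-hydride-catalysed alkene isomerisation (hydrometalation/β-hydride elimination) should move the terminal double bond one position inward and cannot go further because the next carbon is quaternary; no stereocentre is touched.

Step 4
Reactants: 7 (2R,5S)-2-tert-butyl-5-methyl-5-[(E)-prop-1-enyl]-1,3-dioxolan-4-one; 8 N,O-dimethylhydroxylamine hydrochloride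
Product: 9 (S,E)-2-hydroxy-N-methoxy-N,2-dimethylpent-3-enamide
Conditions: MeNHOMe·HCl (2.5 equiv), iPrMgCl (5 equiv), THF, −20 → 0 °C; aq. NH4Cl
Reagents that add atoms: N,O-dimethylhydroxylamine hydrochloride 8, CNOC.Cl
Why: Weinreb amide formation by aminolysis of the acylal-type lactone with the chloromagnesium amide, after which the hemiacetal alkoxide sheds pivalaldehyde; no bond to the quaternary centre is broken.

Step 5
Reactants: 9 (S,E)-2-hydroxy-N-methoxy-N,2-dimethylpent-3-enamide; 10 ethylmagnesium bromide
Product: 11 (S,E)-4-hydroxy-4-methylhept-5-en-3-one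
Conditions: EtMgBr (3 equiv), THF, 0 °C; aq. NH4Cl
Reagents that add atoms: ethylmagnesium bromide 10, CC[Mg]Br
Why: Weinreb ketone synthesis, in which the tertiary OH is first deprotonated and one further equivalent adds to give a magnesium-chelated tetrahedral adduct that is stable until work-up, so over-addition and an α-ketol shift of the alkoxide are avoided.

Step 6
Reactants: 11 (S,E)-4-hydroxy-4-methylhept-5-en-3-one; 12 N-phthaloylglycyl chloride
Product: 13 (S,E)-4-methyl-3-oxohept-5-en-4-yl 2-(1,3-dioxoisoindolin-2-yl)acetate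
Conditions: pyridine, DMAP (0.2 equiv), CH2Cl2, 0 °C → rt
Reagents that add atoms: N-phthaloylglycyl chloride 12, O=C(Cl)CN1C(=O)c2ccccc2C1=O
Why: DMAP-catalysed esterification of a tertiary alcohol with an acid chloride through the N-acylpyridinium salt, which leaves the C–O bond of the stereocentre intact.

Step 7
Reactants: 13 (S,E)-4-methyl-3-oxohept-5-en-4-yl 2-(1,3-dioxoisoindolin-2-yl)acetate
Product: 14 (S)-2-methyl-1,3-dioxopentan-2-yl 2-(1,3-dioxoisoindolin-2-yl)acetate
Conditions: O3, CH2Cl2, −78 °C; PPh3, −78 °C → rt; used without purification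
Reagents that add atoms: ozone, [O-][O+]=O
Why: ozonolysis with reductive work-up should cleave the only C=C bond (the imide arene is electron-poor and inert) and unveil the non-enolisable aldehyde that becomes C6.

Step 8
Reactants: 14 (S)-2-methyl-1,3-dioxopentan-2-yl 2-(1,3-dioxoisoindolin-2-yl)acetate
Product: 15 2-[(5S)-5-methyl-2-oxo-5-propanoyl-2,5-dihydrofuran-3-yl]isoindoline-1,3-dione
Conditions: DBU (1.5 equiv), 4 Å molecular sieves, MeCN, 0 °C → rt
Reagents that add atoms: none
Why: intramolecular aldol (Knoevenagel-type) condensation, the amine-base butenolide closure known for arylacetates of α-hydroxy ketones: the CH2 flanked by ester and imide should add 5-exo to the aldehyde (far more electrophilic than the ketone) and lose water by E1cB to give ring B, C5 being quaternary and unaffected.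

Step 9
Reactants: 15 2-[(5S)-5-methyl-2-oxo-5-propanoyl-2,5-dihydrofuran-3-yl]isoindoline-1,3-dione; 16 1-acetyl-1H-benzotriazole
Product: 17 2-[(5S)-5-methyl-5-(2-methyl-3-oxobutanoyl)-2-oxo-2,5-dihydrofuran-3-yl]isoindoline-1,3-dione (C3 epimers and enol)
Conditions: 1-acetylbenzotriazole (1.3 equiv), MgBr2·OEt2 (2.5 equiv), iPr2NEt (3 equiv), CH2Cl2, rt; dilute aq. HCl wash
Reagents that add atoms: 1-acetyl-1H-benzotriazole 16, CC(=O)n1nnc2ccccc21
Why: soft-enolisation crossed Claisen C-acylation, in which the magnesium-chelated ketone is enolised by the tertiary amine at its only α-CH2 and acylated on carbon, the product resting as a magnesium diketonate chelate so that no strong base meets the butenolide or the imide (the new centre C3 is enolisable and need not be controlled).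

Step 10
Reactants: 17 2-[(5S)-5-methyl-5-(2-methyl-3-oxobutanoyl)-2-oxo-2,5-dihydrofuran-3-yl]isoindoline-1,3-dione; 18 iodomethane
Product: 21 2-[(3S,3aR,7aS)-7-hydroxy-3,6,7a-trimethyl-2,5-dioxo-2,3,3a,4,5,7a-hexahydro-1-benzofuran-3-yl]isoindoline-1,3-dione (5S,6R,8S in the plan's locants), via dilithium dienolate 19 (not isolated), via dilithium lactone enolate 20 (not isolated)
Conditions: 17 added to LiN(iPr)2 (2.1 equiv), THF, −78 → −40 °C; MeI (1.2 equiv), DMPU (2 equiv), −78 °C; aq. NH4Cl
Reagents that add atoms: iodomethane 18, CI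
Why: LiN(iPr)2 should remove first the C3–H between the two ketones and then a proton of the terminal methyl group, the terminal carbon C1 of the resulting dienolate should add to C6, the β-carbon of the imido-butenolide, and the lactone enolate so formed should be methylated at C8 by MeI. The closest known reaction types are the terminal-carbon (γ) reactions of 1,3-diketone dianions, conjugate additions to N,N-diacyl dehydroamino esters and C-alkylation of α-phthalimido ester enolates, here run as a Michael addition with enolate trapping. Ring A closes in the 6-(enolendo)-exo-trig mode, the C6=C8 bond being exocyclic to the new ring. C6 is set by the tether: C1 can reach only the butenolide face on which C5 carries the acyl chain, so the ring fusion must be cis (6R). C8 is set by the folded bicycle: MeI should approach the enolate anti to the C1 methylene on the adjacent C6, that is on the convex face, which places CH3 cis to H-6 and nitrogen on the concave face (8S). The step needs closure through carbon and methylation at C8 only: the butenolide has neither α- nor γ-hydrogen, C5 is quaternary so only one diketone terminus can be deprotonated, the 3-methyl group disfavours the lithium-chelated W-form of the dienolate that would hold C1 away from C6, closure through oxygen would be undone by E1cB under the same base, and the chelated lithium diketonate left after cyclisation should be far less reactive towards MeI at −78 °C than the lactone enolate.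

Step 11
Reactants: 21 2-[(3S,3aR,7aS)-7-hydroxy-3,6,7a-trimethyl-2,5-dioxo-2,3,3a,4,5,7a-hexahydro-1-benzofuran-3-yl]isoindoline-1,3-dione
Product: 23 tert-butyl N-[(3S,3aR,7aS)-7-hydroxy-3,6,7a-trimethyl-2,5-dioxo-2,3,3a,4,5,7a-hexahydro-1-benzofuran-3-yl]carbamate, via free amine 22 (not isolated)
Conditions: N2H4·H2O (4 equiv), EtOH, rt → 40 °C; filter, evaporate with toluene; Boc2O (3 equiv), NaHCO3, THF/H2O, 45 °C; citric acid work-up
Reagents that add atoms: di-tert-butyl dicarbonate, CC(C)(C)OC(=O)OC(=O)OC(C)(C)C
Why: Ing–Manske hydrazinolysis should release the C8 amine while the 1,3-dione sits as its unreactive hydrazinium enolate and the lactone carbonyl is shielded by the quaternary C8, and carbamoylation with Boc2O then protects nitrogen for the strongly basic next step; no stereocentre is touched.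

Step 12
Reactants: 24 sorbic acid ((2E,4E)-hexa-2,4-dienoic acid); 8 N,O-dimethylhydroxylamine hydrochloride
Product: 25 (2E,4E)-N-methoxy-N-methylhexa-2,4-dienamide
Conditions: EDC·HCl (1.2 equiv), iPr2NEt (2.5 equiv), DMAP (cat.), CH2Cl2, 0 °C → rt
Reagents that add atoms: N,O-dimethylhydroxylamine hydrochloride 8, CNOC.Cl
Why: carbodiimide-mediated amidation should give the Weinreb amide without disturbing the (E,E)-diene.

Step 13
Reactants: 23 tert-butyl N-[(3S,3aR,7aS)-7-hydroxy-3,6,7a-trimethyl-2,5-dioxo-2,3,3a,4,5,7a-hexahydro-1-benzofuran-3-yl]carbamate; 25 (2E,4E)-N-methoxy-N-methylhexa-2,4-dienamide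
Product: 27 tert-butyl N-[(3S,3aR,4Z,7aS)-7-hydroxy-4-[(2E,4E)-1-hydroxyhexa-2,4-dien-1-ylidene]-3,6,7a-trimethyl-2,5-dioxo-2,3,3a,4,5,7a-hexahydro-1-benzofuran-3-yl]carbamate, via trilithium trianion 26 (not isolated)
Conditions: LiN(iPr)2 (3.2 equiv), THF/DMPU, −78 → −30 °C; 25 (1.3 equiv), −78 → −40 °C; aq. HCl to pH 3
Reagents that add atoms: (2E,4E)-N-methoxy-N-methylhexa-2,4-dienamide 25, C/C=C/C=C/C(=O)N(C)OC
Why: γ-acylation of a cyclic 1,3-dione polyanion with a Weinreb amide: after the enol and carbamate protons the third equivalent of base removes a C1 proton (the only enolisable carbon left), and this hard carbanion should add 1,2 to give a chelated tetrahedral adduct that is released on acidic quench as the acyl-dione, which should settle as the hydrogen-bonded (Z)-enol; the lithiated carbamate is not electrophilic, and C5, C6 and C8 carry no acidic hydrogen.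

Step 14
Reactants: 28 mono-tert-butyl fumarate ((E)-4-tert-butoxy-4-oxobut-2-enoic acid)
Product: 29 tert-butyl (E)-4-chloro-4-oxobut-2-enoate
Conditions: (COCl)2 (1.2 equiv), DMF (cat.), CH2Cl2, 0 °C → rt; evaporate, use crude
Reagents that add atoms: oxalyl chloride, O=C(Cl)C(=O)Cl
Why: acid chloride formation through the chloroiminium salt of DMF is mild enough to keep the tert-butyl ester and the (E)-alkene.

Step 15
Reactants: 27 tert-butyl N-[(3S,3aR,4Z,7aS)-7-hydroxy-4-[(2E,4E)-1-hydroxyhexa-2,4-dien-1-ylidene]-3,6,7a-trimethyl-2,5-dioxo-2,3,3a,4,5,7a-hexahydro-1-benzofuran-3-yl]carbamate; 29 tert-butyl (E)-4-chloro-4-oxobut-2-enoate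
Product: 31 tert-butyl (E)-4-{[(3S,3aR,4Z,7aS)-7-hydroxy-4-[(2E,4E)-1-hydroxyhexa-2,4-dien-1-ylidene]-3,6,7a-trimethyl-2,5-dioxo-2,3,3a,4,5,7a-hexahydro-1-benzofuran-3-yl]amino}-4-oxobut-2-enoate, via ammonium trifluoroacetate 30 (not isolated)
Conditions: TFA, anisole, CH2Cl2, 0 °C; evaporate; 29 (1.5 equiv), then 2,6-lutidine (3 equiv), CH2Cl2, −20 → 0 °C; aq. NaHCO3, then pH 3
Reagents that add atoms: tert-butyl (E)-4-chloro-4-oxobut-2-enoate 29, CC(C)(C)OC(=O)/C=C/C(Cl)=O
Why: acidolysis of the Boc group followed by N-acylation with an acid chloride under weak base, in which the amine is set free only when the acylating agent is already present (forestalling its condensation with the neighbouring acyl-dione) and any enol ester formed should be cleaved again by the bicarbonate work-up.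

Step 16
Reactants: 31 tert-butyl (E)-4-{[(3S,3aR,4Z,7aS)-7-hydroxy-4-[(2E,4E)-1-hydroxyhexa-2,4-dien-1-ylidene]-3,6,7a-trimethyl-2,5-dioxo-2,3,3a,4,5,7a-hexahydro-1-benzofuran-3-yl]amino}-4-oxobut-2-enoate
Product: 32 sorbicillactone A
Conditions: TFA/CH2Cl2, anisole, 0 °C → rt; evaporate
Reagents that add atoms: none
Why: acidolytic cleavage of the tert-butyl ester (E1 loss of isobutene) under anhydrous conditions should leave the lactone, the fumaramide and the enolised triketone untouched.

**Compound list**

1 | (R)-lactic acid | C[C@@H](O)C(=O)O | starting material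
2 | pivalaldehyde | CC(C)(C)C=O | starting material
3 | (2R,5R)-2-tert-butyl-5-methyl-1,3-dioxolan-4-one | C[C@H]1O[C@@H](C(C)(C)C)OC1=O | intermediate
4 | allyl bromide | C=CCBr | starting material
5 | lithium (2R)-2-tert-butyl-5-methyl-1,3-dioxol-4-olate (enolate of 3, formed in the flask) | [Li+].CC1=C([O-])O[C@H](C(C)(C)C)O1 | intermediate
6 | (2R,5S)-5-allyl-2-tert-butyl-5-methyl-1,3-dioxolan-4-one | C[C@@]1(CC=C)O[C@@H](C(C)(C)C)OC1=O | intermediate
7 | (2R,5S)-2-tert-butyl-5-methyl-5-[(E)-prop-1-enyl]-1,3-dioxolan-4-one | C[C@@]1(/C=C/C)O[C@@H](C(C)(C)C)OC1=O | intermediate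
8 | N,O-dimethylhydroxylamine hydrochloride | CNOC.Cl | starting material
9 | (S,E)-2-hydroxy-N-methoxy-N,2-dimethylpent-3-enamide | C[C@@](C(=O)N(C)OC)(/C=C/C)O | intermediate
10 | ethylmagnesium bromide | CC[Mg]Br | starting material
11 | (S,E)-4-hydroxy-4-methylhept-5-en-3-one | C[C@@](C(=O)CC)(/C=C/C)O | intermediate
12 | N-phthaloylglycyl chloride | O=C(Cl)CN1C(=O)c2ccccc2C1=O | starting material
13 | (S,E)-4-methyl-3-oxohept-5-en-4-yl 2-(1,3-dioxoisoindolin-2-yl)acetate | C[C@@](C(=O)CC)(/C=C/C)OC(=O)CN1C(=O)c2ccccc2C1=O | intermediate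
14 | (S)-2-methyl-1,3-dioxopentan-2-yl 2-(1,3-dioxoisoindolin-2-yl)acetate | C[C@@](C(=O)CC)(C=O)OC(=O)CN1C(=O)c2ccccc2C1=O | intermediate
15 | 2-[(5S)-5-methyl-2-oxo-5-propanoyl-2,5-dihydrofuran-3-yl]isoindoline-1,3-dione | CCC(=O)[C@@]1(C)OC(=O)C(N2C(=O)c3ccccc3C2=O)=C1 | intermediate
16 | 1-acetyl-1H-benzotriazole | CC(=O)n1nnc2ccccc21 | starting material
17 | 2-[(5S)-5-methyl-5-(2-methyl-3-oxobutanoyl)-2-oxo-2,5-dihydrofuran-3-yl]isoindoline-1,3-dione (C3 unspecified) | CC(=O)C(C)C(=O)[C@@]1(C)OC(=O)C(N2C(=O)c3ccccc3C2=O)=C1 | intermediate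
18 | iodomethane | CI | starting material
19 | dilithium dienolate of 17 (O-lithiated at C2 and C4, terminal C1 methylene; formed in the flask) | [Li+].[Li+].C=C([O-])C(C)=C([O-])[C@@]1(C)OC(=O)C(N2C(=O)c3ccccc3C2=O)=C1 | intermediate
20 | dilithium salt of the cyclised (5S,6R) bicycle: C2/C4 diketonate and C7 lactone enolate with C8 sp2 (formed in the flask) | [Li+].[Li+].O=C1C(C)=C([O-])[C@@]2(C)OC([O-])=C(N3C(=O)c4ccccc4C3=O)[C@H]2C1 | intermediate
21 | 2-[(3S,3aR,7aS)-7-hydroxy-3,6,7a-trimethyl-2,5-dioxo-2,3,3a,4,5,7a-hexahydro-1-benzofuran-3-yl]isoindoline-1,3-dione | O=C1C(C)=C(O)[C@@]2(C)OC(=O)[C@@](C)(N3C(=O)c4ccccc4C3=O)[C@H]2C1 | intermediate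
22 | (3S,3aR,7aS)-3-amino-7-hydroxy-3,6,7a-trimethyl-3a,4-dihydro-1-benzofuran-2,5(3H,7aH)-dione (formed in the flask) | O=C1C(C)=C(O)[C@@]2(C)OC(=O)[C@@](C)(N)[C@H]2C1 | intermediate
23 | tert-butyl N-[(3S,3aR,7aS)-7-hydroxy-3,6,7a-trimethyl-2,5-dioxo-2,3,3a,4,5,7a-hexahydro-1-benzofuran-3-yl]carbamate | O=C1C(C)=C(O)[C@@]2(C)OC(=O)[C@@](C)(NC(=O)OC(C)(C)C)[C@H]2C1 | intermediate
24 | sorbic acid, (2E,4E)-hexa-2,4-dienoic acid | C/C=C/C=C/C(=O)O | starting material
25 | (2E,4E)-N-methoxy-N-methylhexa-2,4-dienamide | C/C=C/C=C/C(=O)N(C)OC | intermediate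
26 | trilithium trianion of 23 (C2/C4 bis-enolate with C1=C2 double bond, N-lithiated carbamate; formed in the flask) | [Li+].[Li+].[Li+].[O-]C=1C(C)=C([O-])[C@@]2(C)OC(=O)[C@@](C)([N-]C(=O)OC(C)(C)C)[C@H]2C=1 | intermediate
27 | tert-butyl N-[(3S,3aR,4Z,7aS)-7-hydroxy-4-[(2E,4E)-1-hydroxyhexa-2,4-dien-1-ylidene]-3,6,7a-trimethyl-2,5-dioxo-2,3,3a,4,5,7a-hexahydro-1-benzofuran-3-yl]carbamate | C/C=C/C=C/C(O)=C1/C(=O)C(C)=C(O)[C@@]2(C)OC(=O)[C@@](C)(NC(=O)OC(C)(C)C)[C@@H]12 | intermediate
28 | mono-tert-butyl fumarate, (E)-4-tert-butoxy-4-oxobut-2-enoic acid | CC(C)(C)OC(=O)/C=C/C(=O)O | starting material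
29 | tert-butyl (E)-4-chloro-4-oxobut-2-enoate | CC(C)(C)OC(=O)/C=C/C(Cl)=O | intermediate
30 | ammonium trifluoroacetate of the N-deprotected sorbyl compound (C8–NH3+; formed in the flask) | C/C=C/C=C/C(O)=C1/C(=O)C(C)=C(O)[C@@]2(C)OC(=O)[C@@](C)([NH3+])[C@@H]12.[O-]C(=O)C(F)(F)F | intermediate
31 | tert-butyl (E)-4-{[(3S,3aR,4Z,7aS)-7-hydroxy-4-[(2E,4E)-1-hydroxyhexa-2,4-dien-1-ylidene]-3,6,7a-trimethyl-2,5-dioxo-2,3,3a,4,5,7a-hexahydro-1-benzofuran-3-yl]amino}-4-oxobut-2-enoate | C/C=C/C=C/C(O)=C1/C(=O)C(C)=C(O)[C@@]2(C)OC(=O)[C@@](C)(NC(=O)/C=C/C(=O)OC(C)(C)C)[C@@H]12 | intermediate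
32 | sorbicillactone A | C/C=C/C=C/C(O)=C1/C(=O)C(C)=C(O)[C@@]2(C)OC(=O)[C@@](C)(NC(=O)/C=C/C(=O)O)[C@@H]12 | target

**Step count**

Total: 16 steps. Longest linear sequence: 14 steps (steps 1–11, 13, 15 and 16); steps 12 and 14 prepare the two acylating agents.

**Steps most likely to fail**

Step 10. The amide base may add to the butenolide or to an imide carbonyl before the second deprotonation. The dienolate may stay in its chelated form and fail to close, or close through oxygen. The α-imido lactone enolate may rearrange onto an imide carbonyl before it is methylated, or methylation may also occur at C3. The fallback separates the two bond formations and takes the strong base out of the cyclisation; it sets out from 17 and returns at 21. Treatment of 17 with Me3SiOTf/Et3N in CH2Cl2 should give the 1,3-bis(trimethylsilyloxy)diene F1. TiCl4 in CH2Cl2 at −78 °C should then bring about an intramolecular Mukaiyama–Michael addition of its terminal carbon to C6. Aqueous work-up should give the cis-fused lactone without the C8 methyl group F2 (either C8 epimer). Deprotonation of the enol and of C8–H with LiN(SiMe3)2 (2.2 equiv) and addition of MeI should then methylate C8 on the convex face to give 21.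

Step 13. Trianion formation may be incomplete, or the carbanion may add in a conjugate sense to the dienamide. The N-methoxy amide may be degraded by excess base. On warming, the C6–C8 bond may open by retro-Michael reaction and so scramble C6 and C8. The fallback replaces acyl substitution by aldol addition and oxidation; it sets out from 23 and returns at 27. The trianion 26, generated as in step 13, is treated at −78 °C with (2E,4E)-hexa-2,4-dienal, which should add 1,2 quickly and give the C1 dienyl carbinol F3 (mixture of diastereomers). Oxidation of this doubly allylic alcohol with MnO2 in CH2Cl2, or with Dess–Martin periodinane, should give 27.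

Step 11. Cleavage of the hindered imide on the quaternary C8 may be slow enough for hydrazinolysis of the lactone or condensation of hydrazine with a ring carbonyl to compete. The fallback is a reductive cleavage; it sets out from 21 and returns at 22. NaBH4 in iPrOH/H2O should reduce one imide carbonyl and open the ring to the 2-(hydroxymethyl)benzamide F4, while the dione, present as its sodium enolate, and the hindered lactone should resist. Warming in AcOH at 80 °C should then lactonise the hydroxy amide to phthalide and expel amine 22, which is carbamoylated with Boc2O as in step 11 to reach 23.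

**Further compounds**

F1 | step 10 | 2-[(5S)-5-[2-methyl-1,3-bis(trimethylsilyloxy)buta-1,3-dienyl]-5-methyl-2-oxo-2,5-dihydrofuran-3-yl]isoindoline-1,3-dione | C=C(O[Si](C)(C)C)C(C)=C(O[Si](C)(C)C)[C@@]1(C)OC(=O)C(N2C(=O)c3ccccc3C2=O)=C1
F2 | step 10 | 2-[(3aR,7aS)-7-hydroxy-6,7a-dimethyl-2,5-dioxo-2,3,3a,4,5,7a-hexahydro-1-benzofuran-3-yl]isoindoline-1,3-dione (C3 of the benzofuranone, C8 in the plan's locants, unspecified) | O=C1C(C)=C(O)[C@@]2(C)OC(=O)C(N3C(=O)c4ccccc4C3=O)[C@H]2C1
F3 | step 13 | tert-butyl N-[(3S,3aR,7aS)-7-hydroxy-4-[(2E,4E)-1-hydroxyhexa-2,4-dienyl]-3,6,7a-trimethyl-2,5-dioxo-2,3,3a,4,5,7a-hexahydro-1-benzofuran-3-yl]carbamate (C4 and carbinol centres unspecified) | C/C=C/C=C/C(O)C1C(=O)C(C)=C(O)[C@@]2(C)OC(=O)[C@@](C)(NC(=O)OC(C)(C)C)[C@@H]12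
F4 | step 11 | N-[(3S,3aR,7aS)-7-hydroxy-3,6,7a-trimethyl-2,5-dioxo-2,3,3a,4,5,7a-hexahydro-1-benzofuran-3-yl]-2-(hydroxymethyl)benzamide | O=C1C(C)=C(O)[C@@]2(C)OC(=O)[C@@](C)(NC(=O)c3ccccc3CO)[C@H]2C1
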